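The numbers of this flask come from no measurement; the run is a simulation.

Slowness matters in this flask only if steps 1 and 2 fail to reach their balance within the run, so the reckoning asks where that balance lies and how long the approach takes.

    substrate + coupling partner ⇌ target (K1 = 30.6 /M, k1 = 3.62 /M/min)
    substrate + coupling partner ⇌ isomer of the product (K2 = 1420 /M, k2 = 2.01 /M/min)
    target + free catalyst ⇌ isomer of the product + free catalyst, rate k3*[free catalyst]*[target] forward; the back reaction follows from the equilibrium constant (k3 = 3870 /M/min)
    substrate + free catalyst → spent catalyst (k4 = 0.874 /M/min)

substrate 0.063 M; coupling partner 0.0599 M; free catalyst 63 µM; time 8.0 h

- why nothing more happens at 8.0 h, or that something still does (all of the substrate has reacted / forward and back rates have come level / the coupling partner has run out first / it is still moving / no working catalyst is left)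
- the target standing at 8.0 h, as a percentage of the substrate charged
- the isomer of the product standing at 8.0 h, as a percentage of the substrate charged

- the reaction counts as stopped when no species that holds the substrate changes by six tenths of a point or more over the second half of the time
- run time (flask): 8.0 h

In the first instants of this flask, step 1 runs ahead of step 2 because its rate constant is larger. By forward rates, target forms 1.8 times as fast as isomer of the product, and the forward half-life of substrate by step 1 is 3.20 min. Free catalyst then carries target on, with a forward half-life of 2.8 min. That is shorter than the 12.6 min the catalyst has as a half-life at charged substrate.

In the middle, the coupling comes to balance. By my reckoning, steps 1 and 2 act together with the constant 1450 /M, and one quadratic in the charges gives a converted fraction of 87.5%. That leaves 12.5% of the substrate standing, and this remainder goes on killing catalyst in a pseudo-first-order way.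

Time drops out of one quotient. At balance the forward and back rates of step 1 are level, and so are those of step 2. Dividing the one equality by the other cancels substrate and coupling partner too. What stands is the split, isomer of the product over target at balance, equal to K2 over K1: 46.4. This is thermodynamic control. Near the reckoned balance, the relaxation time of a coupling is one over its forward constant times free substrate plus free coupling partner, plus its back constant. That gives 6.09 min for step 1 and 37.1 min for step 2, both far shorter than the run. The reckoned end state is therefore forward and back rates have come level. The converted fraction divides by the split, giving 1.84% of target and 85.6% of isomer of the product.

The forecast gives forward and back rates have come level, 1.8% and 85.6%, on the ground that “the mixture reaches true equilibrium well before 8 h”.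

This flask gives forward and back rates have come level, with 1.84% of target and 85.6% of isomer of the product. Over the second half of the time, the largest change in this flask is 0.0073 percentage points. The neighbour charged with 0.024 M of coupling partner ends with 62% of its substrate standing and 0.790% of target. The split of 46.4 times that target gives 36.7% of isomer of the product, and that neighbour stands at 36.6%.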